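The route rests on cutting unit B, the central dihydrobenzofuran, between C2 and C3, after disconnecting the stilbene alkene and the C3(unit B)–C4(unit C) bond. The key step exploits the C2–H bond of unit B: it is benzylic, flanked by O1 and the 4-oxyphenyl ring, and sits 1,5 to C3. A rhodium carbene at C3, released from an ortho-(4-methoxybenzyloxy)aryl diazoacetate that already carries the C6 bromide, inserts into this bond, closing the furan ring of unit B and setting C2 (R) in one operation. The cis C3 ester is a temporary handle, later exchanged for the unit C aryl group; unit A (the 7-oxygenated unit) is attached by a Heck reaction.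

Key step: step 4

Assumption: dirhodium tetrakis[N-phthaloyl-(S)-tert-leucinate], Rh2(S-PTTL)4, is taken to give the (2R,3S) cis ester and Rh2(R-PTTL)4 its mirror image; if the sense is the opposite, the two catalysts are exchanged between steps 4 and 8 and nothing else changes. Unit C is the 6-oxygenated dihydrobenzofuran bonded through its C4 to C3 of unit B.

**Unit B core**

Step 1
Reactants: 1 2-(4-bromo-2-hydroxyphenyl)acetic acid
Product: 2 methyl 2-(4-bromo-2-hydroxyphenyl)acetate
Conditions: MeOH, H2SO4 (cat.), reflux; NaHCO3 work-up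
Reagents that add atoms: methanol, CO
Why: Fischer esterification in excess methanol converts the acid selectively, the phenol stays free, and any benzofuranone formed by lactonisation is reopened to the same hydroxy ester by acidic methanolysis.

Step 2
Reactants: 2 methyl 2-(4-bromo-2-hydroxyphenyl)acetate; 3 4-methoxybenzyl chloride
Product: 4 methyl 2-[4-bromo-2-(4-methoxybenzyloxy)phenyl]acetate
Conditions: K2CO3, KI (cat.), DMF, 60 °C
Reagents that add atoms: none
Why: Williamson etherification, in which the carbonate-generated phenoxide displaces the benzylic chloride by SN2 while the ester α-CH2 is not acidic enough to compete.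

Step 3
Reactants: 4 methyl 2-[4-bromo-2-(4-methoxybenzyloxy)phenyl]acetate
Product: 5 methyl 2-diazo-2-[4-bromo-2-(4-methoxybenzyloxy)phenyl]acetate
Conditions: p-ABSA, DBU, MeCN, 0 °C → rt
Reagents that add atoms: 4-acetamidobenzenesulfonyl azide (p-ABSA), CC(=O)Nc1ccc(cc1)S(=O)(=O)N=[N+]=[N-]
Why: Regitz diazo transfer, in which DBU deprotonates the aryl-activated ester and the enolate takes up the terminal nitrogens of the sulfonyl azide, the standard route to aryldiazoacetates.

Step 4
Reactants: 5 methyl 2-diazo-2-[4-bromo-2-(4-methoxybenzyloxy)phenyl]acetate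
Product: 6 methyl (2R,3S)-6-bromo-2-(4-methoxyphenyl)-2,3-dihydro-1-benzofuran-3-carboxylate (cis)
Conditions: Rh2(S-PTTL)4 (1 mol%), toluene, −60 °C, slow addition of 5; recrystallisation
Reagents that add atoms: none
Why: Rh2(S-PTTL)4 displaces N2 from 5 to give an electrophilic donor/acceptor carbene at the future C3, which inserts into the benzylic ether C–H bond through a concerted but asynchronous three-centre transition state with hydride-transfer character, forming C2–C3. The closest known reaction type is the dirhodium tetracarboxylate-catalysed enantioselective intramolecular C–H insertion of aryldiazoacetates into benzyl aryl ethers, which delivers cis-2-aryl-2,3-dihydrobenzofuran-3-carboxylates. The dihydrofuran ring of unit B closes by 1,5-insertion, the carbene carbon bonding to the fifth atom of the C–C(aryl)–C(aryl)–O–CH2 chain, which is the only C–H-bearing position within reach. C2 (R) is set by the catalyst, whose N-phthaloyl-tert-leucinate ligands distinguish the two enantiotopic benzylic hydrogens, and C3 (S, cis) follows from the kinetically controlled geometry of the same transition state, which places the ester and the anisyl group on one face. The step needs chemoselectivity for C–H insertion over attack on the anisyl ring and over carbene dimerisation, which the charge-stabilising oxygen and 4-methoxyphenyl groups at C2, the low temperature and the slow addition secure, while the aryl bromide is inert to the rhodium carbene. Recrystallisation of 6 should raise its enantiomeric purity if needed.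

**Unit A styrene**

Step 5
Reactants: 7 2-(2-hydroxy-3-methoxyphenyl)acetic acid
Product: 9 methyl 2-(5-bromo-2-hydroxy-3-methoxyphenyl)acetate, via bromo acid 8 (not isolated)
Conditions: Br2 (1.0 equiv), MeOH, 0 °C; then reflux; NaHCO3 work-up
Reagents that add atoms: bromine, BrBr; methanol, CO
Why: Electrophilic aromatic bromination goes para to the free phenol, whose two ortho positions are blocked, and the HBr set free then catalyses Fischer esterification in the same methanol solution.

Step 6
Reactants: 9 methyl 2-(5-bromo-2-hydroxy-3-methoxyphenyl)acetate; 3 4-methoxybenzyl chloride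
Product: 10 methyl 2-[5-bromo-3-methoxy-2-(4-methoxybenzyloxy)phenyl]acetate
Conditions: K2CO3, KI (cat.), DMF, 60 °C
Reagents that add atoms: none
Why: Williamson etherification as in step 2; the phenoxide flanked by the methoxy group is hindered but should still be alkylated by the reactive benzylic chloride under iodide catalysis.

Step 7
Reactants: 10 methyl 2-[5-bromo-3-methoxy-2-(4-methoxybenzyloxy)phenyl]acetate
Product: 11 methyl 2-diazo-2-[5-bromo-3-methoxy-2-(4-methoxybenzyloxy)phenyl]acetate
Conditions: p-ABSA, DBU, MeCN, 0 °C → rt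
Reagents that add atoms: 4-acetamidobenzenesulfonyl azide (p-ABSA), CC(=O)Nc1ccc(cc1)S(=O)(=O)N=[N+]=[N-]
Why: Regitz diazo transfer to the ester enolate, as in step 3.

Step 8
Reactants: 11 methyl 2-diazo-2-[5-bromo-3-methoxy-2-(4-methoxybenzyloxy)phenyl]acetate
Product: 12 methyl (2S,3R)-5-bromo-7-methoxy-2-(4-methoxyphenyl)-2,3-dihydro-1-benzofuran-3-carboxylate (cis)
Conditions: Rh2(R-PTTL)4 (1 mol%), toluene, −60 °C, slow addition of 11
Reagents that add atoms: none
Why: Enantioselective intramolecular rhodium carbene C–H insertion as in step 4, run with the mirror-image catalyst so that its chiral carboxylate ligands set C2 as S and the kinetic cis ester (3R) forms by 1,5-insertion.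

Step 9
Reactants: 12 methyl (2S,3R)-5-bromo-7-methoxy-2-(4-methoxyphenyl)-2,3-dihydro-1-benzofuran-3-carboxylate
Product: 13 (2S)-5-bromo-7-methoxy-2-(4-methoxyphenyl)-2,3-dihydro-1-benzofuran-3-carboxylic acid (C3 not defined; either epimer serves)
Conditions: LiOH, THF/MeOH/H2O, rt; then 1 M HCl
Reagents that add atoms: lithium hydroxide, [Li+].[OH-]
Why: Saponification by acyl substitution with hydroxide; C3 may epimerise through the enolate, which is immaterial, whereas C2 is safe because ring opening of that enolate would be a disfavoured retro-5-endo process.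

Step 10
Reactants: 14 3,5-dimethoxyphenylmagnesium chloride (THF solution, 2 equiv)
Product: 15 bis(3,5-dimethoxyphenyl)zinc (titrated THF stock solution, MgCl2 present; used in steps 11 and 18)
Conditions: ZnCl2 (1.0 M in THF, 0.5 equiv per Grignard), THF, 0 °C → rt; stored under argon
Reagents that add atoms: zinc chloride, Cl[Zn]Cl
Why: Salt metathesis (magnesium-to-zinc transmetalation) of two aryl Grignard equivalents with ZnCl2 gives the diarylzinc together with MgCl2, the form of arylzinc reagent that iron/diphosphine catalysts transfer most readily.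

Step 11
Reactants: 13 (2S)-5-bromo-7-methoxy-2-(4-methoxyphenyl)-2,3-dihydro-1-benzofuran-3-carboxylic acid; 15 bis(3,5-dimethoxyphenyl)zinc
Product: 17 (2S,3S)-5-bromo-3-(3,5-dimethoxyphenyl)-7-methoxy-2-(4-methoxyphenyl)-2,3-dihydro-1-benzofuran (trans), via NHPI ester 16 (not isolated)
Conditions: NHPI, DIC, DMAP (cat.), CH2Cl2, rt, then evaporate; 15 (1.5 equiv), Fe(acac)3 (20 mol%), 1,2-bis(diphenylphosphino)benzene (dppBz, 24 mol%), THF/toluene, 0 °C → rt; aqueous HCl work-up
Reagents that add atoms: none
Why: Iron-catalysed decarboxylative Negishi-type arylation of a redox-active ester, in which single-electron reduction of 16 releases CO2 and the C3 benzylic radical, which is arylated on the face opposite the C2 anisyl group to give the trans product (C3 = S), while the Fe(acac)3/dppBz catalyst is not expected to insert into the electron-rich aryl bromide.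

Step 12
Reactants: 17 (2S,3S)-5-bromo-3-(3,5-dimethoxyphenyl)-7-methoxy-2-(4-methoxyphenyl)-2,3-dihydro-1-benzofuran; 18 4,4,5,5-tetramethyl-2-vinyl-1,3,2-dioxaborolane
Product: 19 (2S,3S)-3-(3,5-dimethoxyphenyl)-5-ethenyl-7-methoxy-2-(4-methoxyphenyl)-2,3-dihydro-1-benzofuran (unit A styrene)
Conditions: PdCl2(dppf) (5 mol%), K2CO3, 1,4-dioxane/H2O, 85 °C
Reagents that add atoms: none
Why: Suzuki–Miyaura coupling of the aryl bromide with the vinylboronate; no base-labile site remains and both stereocentres are untouched.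

**Unit C bromide**

Step 13
Reactants: 20 (S)-naringenin
Product: 21 (2S)-5-hydroxy-7-methoxy-2-(4-methoxyphenyl)-2,3-dihydro-4H-chromen-4-one
Conditions: MeOH, PPh3, DIAD, THF, 0 °C → rt
Reagents that add atoms: methanol, CO
Why: Mitsunobu etherification methylates the 7- and 4'-phenols without added base, which avoids base-induced opening of the flavanone, while the 5-OH hydrogen-bonded to the ketone does not react and C2 (S, from the chiral pool) is preserved.

Step 14
Reactants: 21 (2S)-5-hydroxy-7-methoxy-2-(4-methoxyphenyl)-2,3-dihydro-4H-chromen-4-one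
Product: 22 (2S)-7-methoxy-2-(4-methoxyphenyl)-4-oxo-3,4-dihydro-2H-chromen-5-yl trifluoromethanesulfonate
Conditions: Tf2O, pyridine, CH2Cl2, −20 → 0 °C
Reagents that add atoms: trifluoromethanesulfonic anhydride, O=S(=O)(OS(=O)(=O)C(F)(F)F)C(F)(F)F
Why: O-Sulfonylation of the remaining chelated phenol by the strongly electrophilic anhydride with a weak base, which leaves the flavanone ring closed.

Step 15
Reactants: 22 (2S)-7-methoxy-2-(4-methoxyphenyl)-4-oxo-3,4-dihydro-2H-chromen-5-yl trifluoromethanesulfonate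
Product: 23 methyl (2S,3S)-6-methoxy-2-(4-methoxyphenyl)-4-(trifluoromethanesulfonyloxy)-2,3-dihydro-1-benzofuran-3-carboxylate (trans)
Conditions: PhI(OAc)2, conc. H2SO4, HC(OMe)3/MeOH, 0 °C → rt
Reagents that add atoms: methanol, CO
Why: Oxidative ring contraction of a flavanone by trivalent iodine, in which the enol ether formed in acidic orthoformate is iodinated at C3 and the ketal-activated ring A carbon migrates from C4 to C3 with loss of iodobenzene, giving the trans ester while C2 is untouched.

Step 16
Reactants: 23 methyl (2S,3S)-6-methoxy-2-(4-methoxyphenyl)-4-(trifluoromethanesulfonyloxy)-2,3-dihydro-1-benzofuran-3-carboxylate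
Product: 24 methyl (2S,3S)-4-bromo-6-methoxy-2-(4-methoxyphenyl)-2,3-dihydro-1-benzofuran-3-carboxylate (trans)
Conditions: Pd2(dba)3, tBuBrettPhos, KBr, KF, 1,4-dioxane, 130 °C
Reagents that add atoms: potassium bromide, [K+].[Br-]
Why: Palladium-catalysed triflate-to-bromide exchange, by oxidative addition of the aryl triflate to zerovalent palladium carrying the bulky biaryl phosphine, triflate/bromide exchange and C–Br reductive elimination; the trans ester is the stable epimer under these conditions.

Step 17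
Reactants: 24 methyl (2S,3S)-4-bromo-6-methoxy-2-(4-methoxyphenyl)-2,3-dihydro-1-benzofuran-3-carboxylate
Product: 25 (2S,3S)-4-bromo-6-methoxy-2-(4-methoxyphenyl)-2,3-dihydro-1-benzofuran-3-carboxylic acid (trans)
Conditions: LiOH, THF/MeOH/H2O, rt; then 1 M HCl
Reagents that add atoms: lithium hydroxide, [Li+].[OH-]
Why: Saponification; the trans ester gives the trans acid and the aryl bromide is inert to hydroxide.

Step 18
Reactants: 25 (2S,3S)-4-bromo-6-methoxy-2-(4-methoxyphenyl)-2,3-dihydro-1-benzofuran-3-carboxylic acid; 15 bis(3,5-dimethoxyphenyl)zinc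
Product: 27 (2S,3S)-4-bromo-3-(3,5-dimethoxyphenyl)-6-methoxy-2-(4-methoxyphenyl)-2,3-dihydro-1-benzofuran (unit C bromide, trans), via NHPI ester 26 (not isolated)
Conditions: NHPI, DIC, DMAP (cat.), CH2Cl2, rt, then evaporate; 15 (1.5 equiv), Fe(acac)3 (20 mol%), dppBz (24 mol%), THF/toluene, 0 °C → rt; aqueous HCl work-up
Reagents that add atoms: none
Why: Iron-catalysed decarboxylative arylation of a redox-active ester as in step 11, the C3 radical being arylated anti to the C2 anisyl group to give the trans product (C3 = S) with the C4 bromide retained.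

**Union and deprotection**

Step 19
Reactants: 6 methyl (2R,3S)-6-bromo-2-(4-methoxyphenyl)-2,3-dihydro-1-benzofuran-3-carboxylate; 19 unit A styrene
Product: 28 methyl (2R,3S)-6-{(E)-2-[(2S,3S)-3-(3,5-dimethoxyphenyl)-7-methoxy-2-(4-methoxyphenyl)-2,3-dihydro-1-benzofuran-5-yl]ethenyl}-2-(4-methoxyphenyl)-2,3-dihydro-1-benzofuran-3-carboxylate
Conditions: Pd(OAc)2 (5 mol%), P(o-tol)3, NaOAc, DMA, 110 °C
Reagents that add atoms: none
Why: Mizoroki–Heck reaction, in which oxidative addition of the aryl bromide to zerovalent palladium, syn insertion at the terminal carbon of styrene 19 and syn β-hydride elimination give the E-stilbene, the acetate base being too weak to open the furan rings and any epimerisation at C3 of unit B being harmless because that centre is rebuilt in step 21.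

Step 20
Reactants: 28 the stilbene ester of step 19
Product: 29 (2R)-6-{(E)-2-[(2S,3S)-3-(3,5-dimethoxyphenyl)-7-methoxy-2-(4-methoxyphenyl)-2,3-dihydro-1-benzofuran-5-yl]ethenyl}-2-(4-methoxyphenyl)-2,3-dihydro-1-benzofuran-3-carboxylic acid (C3 of unit B not defined; either epimer serves)
Conditions: LiOH, THF/MeOH/H2O, rt; then 1 M HCl
Reagents that add atoms: lithium hydroxide, [Li+].[OH-]
Why: Saponification as in step 9; C3 of unit B may epimerise without consequence because it becomes a radical in the next step.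

Step 21
Reactants: 29 the stilbene acid of step 20; 27 unit C bromide
Product: 33 nonamethyl ether of the target, via NHPI ester 30 (not isolated), via aryllithium 31 (not isolated), via arylzinc chloride 32 (not isolated)
Conditions: 29: NHPI, DIC, DMAP (cat.), CH2Cl2, rt, then evaporate; 27: n-BuLi, THF, −78 °C, then ZnCl2, → rt; NiCl2·glyme (20 mol%), 4,4'-di-tert-butyl-2,2'-bipyridine (40 mol%), THF/DMF, rt
Reagents that add atoms: none
Why: Nickel-catalysed decarboxylative Negishi-type coupling of a redox-active ester with an arylzinc chloride, in which the C3 radical of unit B is captured by the arylnickel species and reductive elimination occurs on the face anti to the C2 anisyl group, setting C3 as R (trans), with no base present and no halide left to compete.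

Step 22
Reactants: 33 nonamethyl ether of the target
Product: 34 CNP0265934.1 (target)
Conditions: BBr3 (excess), CH2Cl2, −78 °C → rt; MeOH, then aqueous NaHCO3
Reagents that add atoms: none
Why: Lewis-acid ether cleavage, each ArO–CH3 being cleaved by bromide at methyl after coordination to boron; the three 2,3-trans dihydrobenzofurans are the thermodynamic isomers, so any reversible C2–O ionisation should return the same configuration.

**Compound list**

1 | 2-(4-bromo-2-hydroxyphenyl)acetic acid | OC(=O)Cc1ccc(Br)cc1O | starting material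
2 | methyl 2-(4-bromo-2-hydroxyphenyl)acetate | COC(=O)Cc1ccc(Br)cc1O | intermediate
3 | 4-methoxybenzyl chloride | COc1ccc(CCl)cc1 | starting material
4 | methyl 2-[4-bromo-2-(4-methoxybenzyloxy)phenyl]acetate | COC(=O)Cc1ccc(Br)cc1OCc1ccc(OC)cc1 | intermediate
5 | methyl 2-diazo-2-[4-bromo-2-(4-methoxybenzyloxy)phenyl]acetate | COC(=O)C(=[N+]=[N-])c1ccc(Br)cc1OCc1ccc(OC)cc1 | intermediate
6 | methyl (2R,3S)-6-bromo-2-(4-methoxyphenyl)-2,3-dihydro-1-benzofuran-3-carboxylate (cis) | Brc1ccc2c(c1)O[C@@H](c1ccc(OC)cc1)[C@H]2C(=O)OC | intermediate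
7 | 2-(2-hydroxy-3-methoxyphenyl)acetic acid | OC(=O)Cc1cccc(OC)c1O | starting material
8 | 2-(5-bromo-2-hydroxy-3-methoxyphenyl)acetic acid (not isolated) | OC(=O)Cc1cc(Br)cc(OC)c1O | intermediate
9 | methyl 2-(5-bromo-2-hydroxy-3-methoxyphenyl)acetate | COC(=O)Cc1cc(Br)cc(OC)c1O | intermediate
10 | methyl 2-[5-bromo-3-methoxy-2-(4-methoxybenzyloxy)phenyl]acetate | COC(=O)Cc1cc(Br)cc(OC)c1OCc1ccc(OC)cc1 | intermediate
11 | methyl 2-diazo-2-[5-bromo-3-methoxy-2-(4-methoxybenzyloxy)phenyl]acetate | COC(=O)C(=[N+]=[N-])c1cc(Br)cc(OC)c1OCc1ccc(OC)cc1 | intermediate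
12 | methyl (2S,3R)-5-bromo-7-methoxy-2-(4-methoxyphenyl)-2,3-dihydro-1-benzofuran-3-carboxylate (cis) | COc1cc(Br)cc2c1O[C@H](c1ccc(OC)cc1)[C@@H]2C(=O)OC | intermediate
13 | (2S)-5-bromo-7-methoxy-2-(4-methoxyphenyl)-2,3-dihydro-1-benzofuran-3-carboxylic acid (C3 not defined) | COc1cc(Br)cc2c1O[C@H](c1ccc(OC)cc1)C2C(=O)O | intermediate
14 | 3,5-dimethoxyphenylmagnesium chloride (THF solution) | COc1cc(OC)cc([Mg]Cl)c1 | starting material
15 | bis(3,5-dimethoxyphenyl)zinc (THF stock solution) | COc1cc(OC)cc([Zn]c2cc(OC)cc(OC)c2)c1 | intermediate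
16 | 1,3-dioxoisoindolin-2-yl (NHPI) ester of 13 (not isolated) | COc1cc(Br)cc2c1O[C@H](c1ccc(OC)cc1)C2C(=O)ON1C(=O)c2ccccc2C1=O | intermediate
17 | (2S,3S)-5-bromo-3-(3,5-dimethoxyphenyl)-7-methoxy-2-(4-methoxyphenyl)-2,3-dihydro-1-benzofuran (trans) | COc1ccc([C@H]2Oc3c(OC)cc(Br)cc3[C@@H]2c2cc(OC)cc(OC)c2)cc1 | intermediate
18 | 4,4,5,5-tetramethyl-2-vinyl-1,3,2-dioxaborolane | C=CB1OC(C)(C)C(C)(C)O1 | starting material
19 | (2S,3S)-3-(3,5-dimethoxyphenyl)-5-ethenyl-7-methoxy-2-(4-methoxyphenyl)-2,3-dihydro-1-benzofuran (unit A styrene) | COc1ccc([C@H]2Oc3c(OC)cc(C=C)cc3[C@@H]2c2cc(OC)cc(OC)c2)cc1 | intermediate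
20 | (S)-naringenin | O=C1C[C@@H](c2ccc(O)cc2)Oc2cc(O)cc(O)c12 | starting material
21 | (2S)-5-hydroxy-7-methoxy-2-(4-methoxyphenyl)-2,3-dihydro-4H-chromen-4-one | O=C1C[C@@H](c2ccc(OC)cc2)Oc2cc(OC)cc(O)c12 | intermediate
22 | (2S)-7-methoxy-2-(4-methoxyphenyl)-4-oxo-3,4-dihydro-2H-chromen-5-yl trifluoromethanesulfonate | O=C1C[C@@H](c2ccc(OC)cc2)Oc2cc(OC)cc(OS(=O)(=O)C(F)(F)F)c12 | intermediate
23 | methyl (2S,3S)-6-methoxy-2-(4-methoxyphenyl)-4-(trifluoromethanesulfonyloxy)-2,3-dihydro-1-benzofuran-3-carboxylate (trans) | COc1cc(OS(=O)(=O)C(F)(F)F)c2c(c1)O[C@H](c1ccc(OC)cc1)[C@H]2C(=O)OC | intermediate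
24 | methyl (2S,3S)-4-bromo-6-methoxy-2-(4-methoxyphenyl)-2,3-dihydro-1-benzofuran-3-carboxylate (trans) | COc1cc(Br)c2c(c1)O[C@H](c1ccc(OC)cc1)[C@H]2C(=O)OC | intermediate
25 | (2S,3S)-4-bromo-6-methoxy-2-(4-methoxyphenyl)-2,3-dihydro-1-benzofuran-3-carboxylic acid (trans) | COc1cc(Br)c2c(c1)O[C@H](c1ccc(OC)cc1)[C@H]2C(=O)O | intermediate
26 | 1,3-dioxoisoindolin-2-yl (NHPI) ester of 25 (not isolated) | COc1cc(Br)c2c(c1)O[C@H](c1ccc(OC)cc1)[C@H]2C(=O)ON1C(=O)c2ccccc2C1=O | intermediate
27 | (2S,3S)-4-bromo-3-(3,5-dimethoxyphenyl)-6-methoxy-2-(4-methoxyphenyl)-2,3-dihydro-1-benzofuran (unit C bromide, trans) | Brc1cc(OC)cc2c1[C@H](c1cc(OC)cc(OC)c1)[C@@H](c1ccc(OC)cc1)O2 | intermediate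
28 | methyl (2R,3S)-6-{(E)-2-[(2S,3S)-3-(3,5-dimethoxyphenyl)-7-methoxy-2-(4-methoxyphenyl)-2,3-dihydro-1-benzofuran-5-yl]ethenyl}-2-(4-methoxyphenyl)-2,3-dihydro-1-benzofuran-3-carboxylate | COc1ccc([C@H]2Oc3c(OC)cc(/C=C/c4ccc5c(c4)O[C@@H](c4ccc(OC)cc4)[C@H]5C(=O)OC)cc3[C@@H]2c2cc(OC)cc(OC)c2)cc1 | intermediate
29 | (2R)-6-{(E)-2-[(2S,3S)-3-(3,5-dimethoxyphenyl)-7-methoxy-2-(4-methoxyphenyl)-2,3-dihydro-1-benzofuran-5-yl]ethenyl}-2-(4-methoxyphenyl)-2,3-dihydro-1-benzofuran-3-carboxylic acid (C3 of unit B not defined) | COc1ccc([C@H]2Oc3c(OC)cc(/C=C/c4ccc5c(c4)O[C@@H](c4ccc(OC)cc4)C5C(=O)O)cc3[C@@H]2c2cc(OC)cc(OC)c2)cc1 | intermediate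
30 | 1,3-dioxoisoindolin-2-yl (NHPI) ester of 29 (not isolated) | COc1ccc([C@H]2Oc3c(OC)cc(/C=C/c4ccc5c(c4)O[C@@H](c4ccc(OC)cc4)C5C(=O)ON4C(=O)c5ccccc5C4=O)cc3[C@@H]2c2cc(OC)cc(OC)c2)cc1 | intermediate
31 | [(2S,3S)-3-(3,5-dimethoxyphenyl)-6-methoxy-2-(4-methoxyphenyl)-2,3-dihydro-1-benzofuran-4-yl]lithium (not isolated) | [Li]c1cc(OC)cc2c1[C@H](c1cc(OC)cc(OC)c1)[C@@H](c1ccc(OC)cc1)O2 | intermediate
32 | [(2S,3S)-3-(3,5-dimethoxyphenyl)-6-methoxy-2-(4-methoxyphenyl)-2,3-dihydro-1-benzofuran-4-yl]zinc chloride (not isolated) | Cl[Zn]c1cc(OC)cc2c1[C@H](c1cc(OC)cc(OC)c1)[C@@H](c1ccc(OC)cc1)O2 | intermediate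
33 | nonamethyl ether of the target: (2S,3S)-5-{(E)-2-[(2R,3R)-3-[(2S,3S)-3-(3,5-dimethoxyphenyl)-6-methoxy-2-(4-methoxyphenyl)-2,3-dihydro-1-benzofuran-4-yl]-2-(4-methoxyphenyl)-2,3-dihydro-1-benzofuran-6-yl]ethenyl}-3-(3,5-dimethoxyphenyl)-7-methoxy-2-(4-methoxyphenyl)-2,3-dihydro-1-benzofuran | COc1ccc([C@H]2Oc3c(OC)cc(/C=C/c4ccc5c(c4)O[C@@H](c4ccc(OC)cc4)[C@@H]5c4cc(OC)cc5c4[C@H](c4cc(OC)cc(OC)c4)[C@@H](c4ccc(OC)cc4)O5)cc3[C@@H]2c2cc(OC)cc(OC)c2)cc1 | intermediate
34 | CNP0265934.1: (2S,3S)-5-{(E)-2-[(2R,3R)-3-[(2S,3S)-3-(3,5-dihydroxyphenyl)-6-hydroxy-2-(4-hydroxyphenyl)-2,3-dihydro-1-benzofuran-4-yl]-2-(4-hydroxyphenyl)-2,3-dihydro-1-benzofuran-6-yl]ethenyl}-3-(3,5-dihydroxyphenyl)-2-(4-hydroxyphenyl)-2,3-dihydro-1-benzofuran-7-ol | Oc1ccc([C@H]2Oc3c(O)cc(/C=C/c4ccc5c(c4)O[C@@H](c4ccc(O)cc4)[C@@H]5c4cc(O)cc5c4[C@H](c4cc(O)cc(O)c4)[C@@H](c4ccc(O)cc4)O5)cc3[C@@H]2c2cc(O)cc(O)c2)cc1 | target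

**Step count and risks**

Total step count: 22. Longest linear sequence: 11 steps (from 7 through steps 5–9, 11, 12 and 19–22).

Steps most likely to fail:

1. Step 21. The hindered arylzinc 32 may transmetalate slowly, so that the benzylic radical dimerises or is reduced before capture; facial selectivity at C3 may erode; aryllithium 31 may undergo proton transfer before zincation. The fallback gives up the preformed organometallic in favour of a cross-electrophile coupling. It sets out from 27: copper-catalysed aromatic Finkelstein exchange (CuI, NaI, trans-N,N'-dimethylcyclohexane-1,2-diamine, 1,4-dioxane, 110 °C) should give (2S,3S)-3-(3,5-dimethoxyphenyl)-4-iodo-6-methoxy-2-(4-methoxyphenyl)-2,3-dihydro-1-benzofuran F1. NHPI ester 30, made from 29 as in step 21, and F1 are then joined by nickel-catalysed reductive decarboxylative arylation (NiBr2·glyme, 4,4'-di-tert-butyl-2,2'-bipyridine, Zn powder, DMA, rt). Here the aryl iodide adds to zerovalent nickel and the resulting arylnickel species traps the C3 radical anti to the C2 anisyl group, which comes back to the route at 33.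

2. Step 15. The triflate makes ring A a poor migrating group, so the C2 anisyl group may shift instead (isoflavone formation), the flavanone may be dehydrogenated to the flavone, or acid may ionise C2–O and erode the configuration. The fallback changes the substrate so that the migrating ring is less electron-poor. It sets out from 21: acetylation (Ac2O, pyridine) should give (2S)-7-methoxy-2-(4-methoxyphenyl)-4-oxo-3,4-dihydro-2H-chromen-5-yl acetate F2. The same trivalent-iodine ring contraction (PhI(OAc)2, H2SO4, HC(OMe)3/MeOH) then gives methyl (2S,3S)-4-acetoxy-6-methoxy-2-(4-methoxyphenyl)-2,3-dihydro-1-benzofuran-3-carboxylate F3. Selective removal of the aryl acetate (K2CO3, MeOH, 0 °C) gives methyl (2S,3S)-4-hydroxy-6-methoxy-2-(4-methoxyphenyl)-2,3-dihydro-1-benzofuran-3-carboxylate F4, and triflation of F4 (Tf2O, pyridine) comes back to the route at 23.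

3. Step 22. Nine ethers must be cleaved while the Lewis acid can ionise the C2–O bonds of three 2-aryl-dihydrobenzofurans and protonate the stilbene, so ring opening, cationic side reactions or incomplete cleavage may occur. The fallback is an acid-free, nucleophilic dealkylation that sets out from 33: a melt with MeMgI (neat, about 160 °C, reduced pressure), in which each O-methyl group is removed as ethane and the phenols emerge as magnesium phenoxides. Mild aqueous NH4Cl work-up comes back directly at 34; no new isolated compound is involved.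

**Further compounds**

F1 | step 21 | (2S,3S)-3-(3,5-dimethoxyphenyl)-4-iodo-6-methoxy-2-(4-methoxyphenyl)-2,3-dihydro-1-benzofuran | Ic1cc(OC)cc2c1[C@H](c1cc(OC)cc(OC)c1)[C@@H](c1ccc(OC)cc1)O2
F2 | step 15 | (2S)-7-methoxy-2-(4-methoxyphenyl)-4-oxo-3,4-dihydro-2H-chromen-5-yl acetate | O=C1C[C@@H](c2ccc(OC)cc2)Oc2cc(OC)cc(OC(C)=O)c12
F3 | step 15 | methyl (2S,3S)-4-acetoxy-6-methoxy-2-(4-methoxyphenyl)-2,3-dihydro-1-benzofuran-3-carboxylate | COc1cc(OC(C)=O)c2c(c1)O[C@H](c1ccc(OC)cc1)[C@H]2C(=O)OC
F4 | step 15 | methyl (2S,3S)-4-hydroxy-6-methoxy-2-(4-methoxyphenyl)-2,3-dihydro-1-benzofuran-3-carboxylate | COc1cc(O)c2c(c1)O[C@H](c1ccc(OC)cc1)[C@H]2C(=O)OC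
F0 | step 22 | none | none
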